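**Retrosynthetic overview**

1. Feature: C2 of the chroman-4-one is quaternary (O1, C3, CH3, side chain). Its methyl carbon and C3 are both bonded to C2, so the methyl is carried as a CH2 bridging C2 and C3 in a cyclopropane fused to the pyranone ring.
2. Disconnections, backwards: aryl MOM ether; the C3–CH2 bond of the cyclopropane (reductive cleavage releases CH3 on C2); the tertiary alcohol (from the trisubstituted alkene, hydrated before the cleavage so that the released primary radical meets no alkene); the C2–CH2 and C3–CH2 bonds (enantioselective methylene transfer from a sulfoxonium ylide to a 2-alkylchromone).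
3. The 2-alkylchromone comes from lateral prenylation of a 2-methylchromone, itself made from 2-bromo-1,4-dimethoxybenzene by acetylation, demethylation, mono-MOM protection and enaminone cyclisation.
4. Ring order: benzene ring bought; pyranone ring in step 4; cyclopropane closed in step 6 and opened again in step 8.

Key step: step 6

Remark on the chemistry: the sense of induction of the lanthanum–lithium binaphtholate catalyst on a chromone cannot be predicted from the acyclic enone cases. The diolate enantiomer used is the one that a first run shows to deliver CH2 to the Si face of C2.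

**Route**

Step 1
Reactants: 1 2-bromo-1,4-dimethoxybenzene, 2 acetyl chloride
Product: 3 1-(4-bromo-2,5-dimethoxyphenyl)ethanone
Conditions: AlCl3 (1.3 equiv), CH2Cl2, 0 °C to rt
Reagents that add atoms: none
Why: Friedel–Crafts acylation: of the two open positions ortho to a methoxy group, the one para to bromine should be attacked, because bromine donates by resonance to its para position and only withdraws at its meta position.

Step 2
Reactants: 3 1-(4-bromo-2,5-dimethoxyphenyl)ethanone
Product: 4 1-(4-bromo-2,5-dihydroxyphenyl)ethanone
Conditions: BBr3 (3 equiv), CH2Cl2, −78 °C to rt; then H2O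
Reagents that add atoms: none
Why: Lewis-acid cleavage of both aryl methyl ethers (bromide attacks the methyl group of the boron-bound ether), to which the ketone and the aryl bromide are inert.

Step 3
Reactants: 4 1-(4-bromo-2,5-dihydroxyphenyl)ethanone
Product: 5 1-[4-bromo-2-hydroxy-5-(methoxymethoxy)phenyl]ethanone
Conditions: MOMCl (1.05 equiv), iPr2NEt (1.5 equiv), CH2Cl2, 0 °C
Reagents that add atoms: chloromethyl methyl ether (MOMCl), COCCl
Why: Chemoselective O-alkylation (MOM ether formation): the 2-OH is held in a hydrogen bond to the acetyl carbonyl and is the poorer nucleophile, so the 5-OH next to bromine should be protected alone.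

Step 4
Reactants: 5 1-[4-bromo-2-hydroxy-5-(methoxymethoxy)phenyl]ethanone, 6 N,N-dimethylacetamide dimethyl acetal
Product: 8 7-bromo-6-(methoxymethoxy)-2-methylchromen-4-one, via enaminone 7 (not isolated)
Conditions: 6 (2 equiv), toluene, 100 °C; then AcOH, 60 °C
Reagents that add atoms: none
Why: Enaminone route to chromones: the amide acetal condenses at the acetyl methyl group, then the phenol adds to the β-carbon of the enaminone and dimethylamine is lost (addition–elimination), which closes the pyranone ring without mineral acid so that the MOM acetal stays.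

Step 5
Reactants: 8 7-bromo-6-(methoxymethoxy)-2-methylchromen-4-one, 9 1-bromo-3-methylbut-2-ene
Product: 11 7-bromo-6-(methoxymethoxy)-2-(4-methylpent-3-enyl)chromen-4-one, via lithium dienolate 10 (not isolated)
Conditions: LiN(iPr)2 (1.1 equiv), THF, −78 °C; then 9 (1.2 equiv), −78 to −40 °C
Reagents that add atoms: none
Why: Lateral (vinylogous) deprotonation of the 2-methyl group gives the cross-conjugated dienolate 10, which should be alkylated by SN2 at the exocyclic carbon because only this restores the pyranone; the aryl bromide is not touched by the amide base at −78 °C.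

Step 6
Reactants: 11 7-bromo-6-(methoxymethoxy)-2-(4-methylpent-3-enyl)chromen-4-one, 12 trimethylsulfoxonium iodide
Product: 14 (1aS,7aR)-4-bromo-5-(methoxymethoxy)-1a-(4-methylpent-3-enyl)-1a,7a-dihydro-1H-cyclopropa[b]chromen-7-one, via dimethylsulfoxonium methylide 13 (not isolated)
Conditions: 12, NaH, THF, reflux; filtered solution of 13 added over 6 h to 11, LaLi3[1,1'-binaphthalene-2,2'-diolate]3 (10 mol %; whichever enantiomer gives 14), NaI (10 mol %), THF/toluene, −55 °C
Reagents that add atoms: none
Why: Proposed new method: the ylide carbon of 13 adds to C2 of the chromone, whose carbonyl oxygen is bound to the lanthanum–lithium binaphtholate, and the enolate so formed attacks the CH2–S carbon with loss of dimethyl sulfoxide (Michael-initiated ring closure, Corey–Chaykovsky cyclopropanation). The closest known reactions are the cyclopropanation of chromones with dimethylsulfoxonium methylide without chiral control and the LaLi3(binaphtholate)3/NaI-catalysed enantioselective cyclopropanation of acyclic enones with the same ylide; new is the rigid s-trans vinylogous ester with a fully substituted β-carbon. The three-membered ring closes in a 3-exo-tet mode, forming C2–CH2 first and C3–CH2 second, and its fusion to the six-membered ring can only be cis. C1a is set in the addition by the chiral pocket of the catalyst, which must deliver CH2 to the Si face of C2 (O1 > C3 > side-chain CH2), and C7a then follows from the cis fusion. The step needs 1,4- over 1,2-addition, which the stabilised sulfoxonium ylide secures because its carbonyl addition is reversible, and addition over deprotonation of the CH2 next to C2, which is helped by Lewis-acid activation of the carbonyl and is not destructive because that deprotonation is reversible. The trisubstituted alkene, the aryl bromide and the MOM acetal are inert to the ylide.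

Step 7
Reactants: 14 (1aS,7aR)-4-bromo-5-(methoxymethoxy)-1a-(4-methylpent-3-enyl)-1a,7a-dihydro-1H-cyclopropa[b]chromen-7-one
Product: 15 (1aS,7aR)-4-bromo-1a-(4-hydroxy-4-methylpentyl)-5-(methoxymethoxy)-1a,7a-dihydro-1H-cyclopropa[b]chromen-7-one
Conditions: Co(acac)2 (20 mol %), PhSiH3 (2 equiv), O2 (1 atm), THF, rt
Reagents that add atoms: dioxygen, O=O
Why: Mukaiyama hydration: a cobalt hydride transfers a hydrogen atom to the less substituted alkene carbon, the tertiary radical is trapped by O2 and the peroxide is reduced by the silane to the Markovnikov tertiary alcohol; the step is placed before the reductive opening because the primary radical released there would otherwise be a hex-5-enyl radical toward this alkene.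

Step 8
Reactants: 15 (1aS,7aR)-4-bromo-1a-(4-hydroxy-4-methylpentyl)-5-(methoxymethoxy)-1a,7a-dihydro-1H-cyclopropa[b]chromen-7-one
Product: 16 (2R)-7-bromo-2-(4-hydroxy-4-methylpentyl)-6-(methoxymethoxy)-2-methyl-2,3-dihydro-4H-chromen-4-one
Conditions: SmI2 (2.2 equiv), MeOH (4 equiv), THF (no HMPA), −78 to 0 °C; aq. NH4Cl
Reagents that add atoms: none
Why: Reductive cleavage of a cyclopropyl ketone by SmI2: the samarium ketyl should break the exocyclic C7a–C1 bond, the one aligned with the carbonyl π system, the primary radical should be quenched in THF without HMPA by hydrogen-atom abstraction from the solvent, and the enolate is protonated by MeOH, so that C1 becomes the methyl group on C2, whose bonds are untouched (descriptor now R).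

Step 9
Reactants: 16 (2R)-7-bromo-2-(4-hydroxy-4-methylpentyl)-6-(methoxymethoxy)-2-methyl-2,3-dihydro-4H-chromen-4-one
Product: 17 (2R)-7-bromo-6-hydroxy-2-(4-hydroxy-4-methylpentyl)-2-methyl-2,3-dihydro-4H-chromen-4-one
Conditions: 3 M aq. HCl, THF, 40 °C
Reagents that add atoms: none
Why: Acid hydrolysis of the MOM acetal: the aqueous medium returns any tertiary cation to the alcohol, and the chromanone ring is not opened under these conditions, so the C2 stereocentre should be kept.

**Compound list**

1 | 2-bromo-1,4-dimethoxybenzene | COc1ccc(OC)c(Br)c1 | starting material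
2 | acetyl chloride | CC(Cl)=O | starting material
3 | 1-(4-bromo-2,5-dimethoxyphenyl)ethanone | CC(=O)c1cc(OC)c(Br)cc1OC | intermediate
4 | 1-(4-bromo-2,5-dihydroxyphenyl)ethanone | CC(=O)c1cc(O)c(Br)cc1O | intermediate
5 | 1-[4-bromo-2-hydroxy-5-(methoxymethoxy)phenyl]ethanone | CC(=O)c1cc(OCOC)c(Br)cc1O | intermediate
6 | N,N-dimethylacetamide dimethyl acetal (1,1-dimethoxy-N,N-dimethylethanamine) | CC(OC)(OC)N(C)C | starting material
7 | (E)-1-[4-bromo-2-hydroxy-5-(methoxymethoxy)phenyl]-3-(dimethylamino)but-2-en-1-one | CN(C)/C(C)=C/C(=O)c1cc(OCOC)c(Br)cc1O | intermediate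
8 | 7-bromo-6-(methoxymethoxy)-2-methylchromen-4-one | Cc1cc(=O)c2cc(OCOC)c(Br)cc2o1 | intermediate
9 | 1-bromo-3-methylbut-2-ene (prenyl bromide) | CC(C)=CCBr | starting material
10 | lithium 7-bromo-6-(methoxymethoxy)-2-methylidene-2H-chromen-4-olate | [Li+].[O-]C1=CC(=C)Oc2cc(Br)c(OCOC)cc12 | intermediate
11 | 7-bromo-6-(methoxymethoxy)-2-(4-methylpent-3-enyl)chromen-4-one | CC(C)=CCCc1cc(=O)c2cc(OCOC)c(Br)cc2o1 | intermediate
12 | trimethylsulfoxonium iodide | C[S+](C)(C)=O.[I-] | starting material
13 | dimethylsulfoxonium methylide | C[S+](C)(=O)[CH2-] | intermediate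
14 | (1aS,7aR)-4-bromo-5-(methoxymethoxy)-1a-(4-methylpent-3-enyl)-1a,7a-dihydro-1H-cyclopropa[b]chromen-7-one (cis-fused; C1 = CH2, C1a = oxygen-bearing fusion carbon, C7a = fusion carbon next to C=O) | CC(C)=CCC[C@]12C[C@H]1C(=O)c1cc(OCOC)c(Br)cc1O2 | intermediate
15 | (1aS,7aR)-4-bromo-1a-(4-hydroxy-4-methylpentyl)-5-(methoxymethoxy)-1a,7a-dihydro-1H-cyclopropa[b]chromen-7-one | CC(C)(O)CCC[C@]12C[C@H]1C(=O)c1cc(OCOC)c(Br)cc1O2 | intermediate
16 | (2R)-7-bromo-2-(4-hydroxy-4-methylpentyl)-6-(methoxymethoxy)-2-methyl-2,3-dihydro-4H-chromen-4-one | CC(C)(O)CCC[C@]1(C)CC(=O)c2cc(OCOC)c(Br)cc2O1 | intermediate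
17 | (2R)-7-bromo-6-hydroxy-2-(4-hydroxy-4-methylpentyl)-2-methyl-2,3-dihydro-4H-chromen-4-one | CC(C)(O)CCC[C@]1(C)CC(=O)c2cc(O)c(Br)cc2O1 | target

**Step count**

Total: 9 steps. Longest linear sequence: 9 steps (from 1 to 17).

**Steps most likely to fail**

1. Step 6 (proposed new method).
What may go wrong: the flat, s-trans chromone may be bound by the catalyst without enough facial discrimination, so that CH2 is delivered to both faces of C2. Reversible deprotonation of the side-chain CH2 next to C2 by the basic ylide or catalyst may also slow the addition.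
Fallback (known chemistry): setting out from 11 and 12, the methylene transfer is run without chiral control (NaH, DMSO, rt to 50 °C; Corey–Chaykovsky cyclopropanation as known for chromones, with 13 formed in the flask). This should give racemic cis-fused 4-bromo-5-(methoxymethoxy)-1a-(4-methylpent-3-enyl)-1a,7a-dihydro-1H-cyclopropa[b]chromen-7-one F1. Preparative chromatography on a chiral stationary phase (supercritical CO2/MeOH) then separates 14 from its (1aR,7aS)-enantiomer F2, and the route is rejoined at 14. Should the chromone not accept the methylene group at all, the fallback given for step 8 also bypasses this step.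

2. Step 8.
What may go wrong:
- Ketyl opening of an aryl ketone is reversible, so cleavage may leak to the endocyclic C1a–C7a bond, which gives a tertiary oxygen-stabilised radical and ring expansion.
- If the primary radical is reduced to an organosamarium, it can expel the β-aryloxide.
- The ketyl can lose bromide.
- The samarium enolate can open the pyranone ring by β-elimination and reclose without selectivity, eroding the enantiomeric purity.

Fallback: the cyclopropane is given up. Setting out from 5, Kabbe condensation with 6-methylhept-5-en-2-one F3 (purchased; pyrrolidine, EtOH, reflux: enamine aldol condensation, then intramolecular oxa-Michael addition) should give racemic 7-bromo-6-(methoxymethoxy)-2-methyl-2-(4-methylpent-3-enyl)chroman-4-one F4. Mukaiyama hydration under the conditions of step 7 should give racemic 7-bromo-2-(4-hydroxy-4-methylpentyl)-6-(methoxymethoxy)-2-methylchroman-4-one F5. Preparative chromatography on a chiral stationary phase separates 16 from its (2S)-enantiomer F6. The route is rejoined at 16, and steps 4 to 8 are not needed.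

3. Step 5.
What may go wrong: proton exchange between the product and the dienolate may lead to double alkylation; the dienolate may be alkylated at C3, attack the allylic bromide in the SN2' sense, or add to chromone that has not yet been deprotonated.
Fallback: the side chain is brought in before the pyranone ring is closed. Setting out from 5, Claisen condensation with ethyl 5-methylhex-4-enoate F7 (purchased; NaH, THF, reflux) should give 1-[4-bromo-2-hydroxy-5-(methoxymethoxy)phenyl]-7-methyloct-6-ene-1,3-dione F8. Cyclodehydration (AcOH, 80 °C) should give 11, where the route is rejoined; steps 4 and 5 are replaced.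

**Further compounds**

F1 | step 6 | racemic cis-fused 4-bromo-5-(methoxymethoxy)-1a-(4-methylpent-3-enyl)-1a,7a-dihydro-1H-cyclopropa[b]chromen-7-one | CC(C)=CCCC12CC1C(=O)c1cc(OCOC)c(Br)cc1O2
F2 | step 6 | (1aR,7aS)-4-bromo-5-(methoxymethoxy)-1a-(4-methylpent-3-enyl)-1a,7a-dihydro-1H-cyclopropa[b]chromen-7-one | CC(C)=CCC[C@@]12C[C@@H]1C(=O)c1cc(OCOC)c(Br)cc1O2
F3 | step 8 | 6-methylhept-5-en-2-one (purchased) | CC(=O)CCC=C(C)C
F4 | step 8 | racemic 7-bromo-6-(methoxymethoxy)-2-methyl-2-(4-methylpent-3-enyl)chroman-4-one | CC(C)=CCCC1(C)CC(=O)c2cc(OCOC)c(Br)cc2O1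
F5 | step 8 | racemic 7-bromo-2-(4-hydroxy-4-methylpentyl)-6-(methoxymethoxy)-2-methylchroman-4-one | CC(C)(O)CCCC1(C)CC(=O)c2cc(OCOC)c(Br)cc2O1
F6 | step 8 | (2S)-7-bromo-2-(4-hydroxy-4-methylpentyl)-6-(methoxymethoxy)-2-methyl-2,3-dihydro-4H-chromen-4-one | CC(C)(O)CCC[C@@]1(C)CC(=O)c2cc(OCOC)c(Br)cc2O1
F7 | step 5 | ethyl 5-methylhex-4-enoate (purchased) | CCOC(=O)CCC=C(C)C
F8 | step 5 | 1-[4-bromo-2-hydroxy-5-(methoxymethoxy)phenyl]-7-methyloct-6-ene-1,3-dione | CC(C)=CCCC(=O)CC(=O)c1cc(OCOC)c(Br)cc1O
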